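(The numbers in the tables were generated by integration for substances that don't exist.)

Count half-lives. For each flask I ask how many relaxation half-lives of the target fit into its time.

| flask | substrate | catalyst | remark | time |
|---|---|---|---|---|
| cedar | 0.48 M | 0.1 mol% | run made earlier |  |
| maple | 0.99 M | 0.1 mol% | run made earlier |  |
| alder | 2.7 M | 0.1 mol% | run made earlier |  |
| south-west | 0.40 M | 0.1 mol% |  | 12 d |
| south | 0.60 M | 0.1 mol% |  | 12 d |
| north | 1.0 M | 0.1 mol% |  | 12 d |
| south-east | 1.5 M | 0.1 mol% |  | 12 d |
| west | 2.5 M | 0.1 mol% |  | 12 d |

| run | time / d | target / % | substrate / % |
|---|---|---|---|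
| cedar | 0.500 | 48 | 7 |
| cedar | 1.04 | 48 | 2 |
| cedar | 2.50 | 36 | 0 |
| cedar | 6.00 | 28 | 1 |
| maple | 1.67 | 36 | 0 |
| maple | 3.00 | 29 | 2 |
| maple | 5.00 | 28 | 2 |
| maple | 6.00 | 28 | 0 |
| alder | 1.67 | 44 | 5 |
| alder | 3.00 | 40 | 0 |
| alder | 5.00 | 41 | 0 |
| alder | 6.00 | 39 | 1 |

(readings scatter by 1.5 percentage points)

- percentages count the substrate that a species holds: one homo dimer counts as two
- target is meant together with its crystals
- solid, in amounts per volume of the solution: crystals
- what was read earlier has a scatter of 1.5 percentage points, one standard deviation
- steps thought possible: substrate + catalyst -> catalyst + target; substrate -> side product; 2 substrate -> homo dimer; crystals <-> target; target + catalyst <-> isomer of the product + catalyst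
- the concentration of target that is asked is that of its free form alone
- "hardly changes" means that all values lie within two and a half points (for a concentration: within two and a half percent of the largest)

- [target] (only what is free in solution) at the end for south-west, south, north, south-east, west, in this order
- how that number moves from the first to the last of them (falls all the way / hardly changes / falls, then rises / rises all the way / rises, then falls)

**Fast rung.** In cedar the substrate reads 7 % at 0.500 d, so its overall half-life there is near 0.130 d. By 1.04 d it reads 2 %, and target stands at 48 %.

**Middle rung.** Then cedar's target sinks towards 28 %, the level maple also reads. I take this as target and isomer of the product relaxing to equilibrium over the catalyst, a pseudo-first-order approach while the catalyst holds. Between 1.04 d and 2.50 d the gap above that level shrinks from 20 percentage points to 8 points. That gives a half-life near 1.10 d, slower than the substrate's. It is a rough reading, given the scatter on so small a gap.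

**The count.** The loading stays at 0.1 mol%, so catalyst concentration follows the charge, and I let the relaxation rate follow it too. Time over cedar's half-life, multiplied by charge over cedar's charge, gives 9.05 for south-west and 56.6 for west. I call this the count of relaxation half-lives. For maple at 3.00 d it gives 5.60, and there target reads 29 %, already beside its later 28 %.

**Slow rung.** The time 12 d is longer than cedar's relaxation half-life, so with the counts above I expect end states in south-west and west. The count gives me no concentration. Alder's 39 %, above maple's 28 %, I read as crystals counted with target.

**The forecast.** It gives 0.112 M, 0.168 M, 0.28 M, 0.35 M and 0.35 M, shape rises all the way: “The row rises, then flattens at the cap.”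

**The flask.** Free c(target) at the end comes to 0.0901 M, 0.149 M, 0.275 M, 0.436 M and 0.680 M, shape rises all the way. West stands at 0.680 M against the forecast's 0.35 M.

    substrate + catalyst → catalyst + target (k = 0.0718 M⁻¹ s⁻¹)
    substrate → side product (k = 1.77 × 10⁻⁵ s⁻¹)
    2 substrate → homo dimer (k = 2.06 × 10⁻⁵ M⁻¹ s⁻¹)
    crystals ⇌ target, rate k4*(cs4 - [target]) while solid is left; crystals form when [target] > cs4 (solubility = 0.680 M, k = 4.35 × 10⁻⁴ s⁻¹)
    target + catalyst ⇌ isomer of the product + catalyst, rate k5*[catalyst]*[target] forward; the back reaction follows from the equilibrium constant (K = 1.40, k = 0.00604 M⁻¹ s⁻¹)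

**Count held.** In south-west the relaxation half-life of dissolved target and isomer of the product by that step alone, at 12.0 d, is 1.94 d, shorter than the time 12 d, which makes 6.19 half-lives against my count of 9.05, and south-west's target goes from 26.0 % at 6.00 d to 22.5 % at 12.0 d. West, with a count of 56.6, has target, crystals counted in it, at 35.3 % at 6.00 d and 35.2 % at 12.0 d, with crystals at 7.96 %.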